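**Strategy.** The plan disconnects ring B of the labdane (labdane numbering) at the C9–C10 bond, between the side-chain-bearing methine and the methyl-bearing quaternary ring-fusion carbon. Because C9 is β to the C17 carboxyl through C8, a tertiary C10 radical can close ring B by conjugate addition. One iron-hydride hydrogen-atom-transfer cyclization of a monocyclic triene ester therefore forms ring B, the C10 quaternary centre and the C9 stereocentre, both relayed from the single C5 stereocentre of an (S)-2,6,6-trimethylcyclohexenyl unit (set by CBS reduction and Claisen transfer) and from a (Z)-enoate made by Still–Gennari olefination. Selenoxide elimination, saponification and isobutyrylation finish the synthesis.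

Key step: step 8

Remark: 2,4,4-trimethylcyclohex-2-en-1-one, geranyl benzoate and methyl bis(2,2,2-trifluoroethyl)phosphonoacetate are taken to be catalogue chemicals; bicyclic compounds are described with labdane numbering (C1–C20).

**Step 1**
Reactants: 1 2,4,4-trimethylcyclohex-2-en-1-one
Product: 2 (1R)-2,4,4-trimethylcyclohex-2-en-1-ol
Conditions: (S)-1-methyl-3,3-diphenyltetrahydro-1H,3H-pyrrolo[1,2-c][1,3,2]oxazaborole (10 mol%), BH3·SMe2, THF, −20 °C; MeOH, then aq. NH4Cl
Reagents that add atoms: none
Why: Corey–Bakshi–Shibata reduction, in which the 2-methylalkenyl flank acts as the large group (as phenyl does in acetophenone), so the (S)-catalyst should deliver hydride to the face that gives the (R)-carbinol in high enantiomeric purity.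

**Step 2**
Reactants: 2 (1R)-2,4,4-trimethylcyclohex-2-en-1-ol
Product: 5 ethyl 2-[(1S)-2,6,6-trimethylcyclohex-2-en-1-yl]acetate, via mixed orthoester 3 (not isolated), via ketene acetal 4 (not isolated)
Conditions: MeC(OEt)3 (5 equiv), EtCO2H (cat.), 140 °C, EtOH distilled off
Reagents that add atoms: triethyl orthoacetate CC(OCC)(OCC)OCC
Why: Johnson–Claisen rearrangement, whose suprafacial [3,3] shift forms the new C–C bond next to the gem-dimethyl carbon on the face that carried the C–O bond, so the (R)-carbinol centre becomes the (S)-configured future C5 and the alkene moves to the methyl-bearing C10=C1 position.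

**Step 3**
Reactants: 5 ethyl 2-[(1S)-2,6,6-trimethylcyclohex-2-en-1-yl]acetate
Product: 6 2-[(1S)-2,6,6-trimethylcyclohex-2-en-1-yl]ethan-1-ol
Conditions: LiAlH4, Et2O, 0 °C to rt; H2O, aq. NaOH work-up
Reagents that add atoms: none
Why: Hydride reduction of the ester to the primary alcohol leaves the trisubstituted alkene and the non-enolisable stereocentre untouched.

**Step 4**
Reactants: 6 2-[(1S)-2,6,6-trimethylcyclohex-2-en-1-yl]ethan-1-ol
Product: 7 (6S)-6-(2-iodoethyl)-1,5,5-trimethylcyclohex-1-ene
Conditions: I2, PPh3, imidazole, CH2Cl2, 0 °C to rt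
Reagents that add atoms: iodine II
Why: Appel-type iodination, in which iodide displaces the oxyphosphonium group of the unhindered primary alcohol by SN2 without touching the alkene.

**Step 5**
Reactants: 7 (6S)-6-(2-iodoethyl)-1,5,5-trimethylcyclohex-1-ene; 8 methyl 2-[bis(2,2,2-trifluoroethoxy)phosphoryl]acetate
Product: 9 methyl (2RS)-2-[bis(2,2,2-trifluoroethoxy)phosphoryl]-4-[(1S)-2,6,6-trimethylcyclohex-2-en-1-yl]butanoate
Conditions: NaH, 8 (2 equiv), DMSO, rt; then 7, 50 °C
Reagents that add atoms: none
Why: SN2 C-alkylation of the sodium salt of the phosphonoacetate joins the C6–C7 tether to the future C8, with excess 8 suppressing double alkylation; the new α-centre becomes trigonal in step 7.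

**Step 6**
Reactants: 10 geranyl benzoate [(2E)-3,7-dimethylocta-2,6-dien-1-yl benzoate]
Product: 12 (2E)-3-methyl-6-oxohex-2-en-1-yl benzoate, via ozonide 11 (not isolated)
Conditions: O3 (1.0 equiv, Sudan Red 7B end point), CH2Cl2, −78 °C; then Me2S, −78 °C to rt
Reagents that add atoms: ozone [O-][O+]=O
Why: Chemoselective ozonolysis, because ozone should attack the electron-rich 6,7-alkene much faster than the 2,3-alkene deactivated by the allylic benzoate, and reductive work-up gives the aldehyde with the (E)-allylic ester intact.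

**Step 7**
Reactants: 9 methyl (2RS)-2-[bis(2,2,2-trifluoroethoxy)phosphoryl]-4-[(1S)-2,6,6-trimethylcyclohex-2-en-1-yl]butanoate; 12 (2E)-3-methyl-6-oxohex-2-en-1-yl benzoate
Product: 13 methyl (2Z,6E)-8-(benzoyloxy)-6-methyl-2-{2-[(1S)-2,6,6-trimethylcyclohex-2-en-1-yl]ethyl}octa-2,6-dienoate
Conditions: KN(SiMe3)2, 18-crown-6, THF, −78 °C
Reagents that add atoms: none
Why: Still–Gennari variant of the Horner–Wadsworth–Emmons reaction, in which the electron-poor bis(trifluoroethyl) phosphonate eliminates rapidly from the kinetic adduct and should give the (Z)-trisubstituted enoate with the ester cis to the C11 chain.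

**Step 8**
Reactants: 13 methyl (2Z,6E)-8-(benzoyloxy)-6-methyl-2-{2-[(1S)-2,6,6-trimethylcyclohex-2-en-1-yl]ethyl}octa-2,6-dienoate
Product: 14 methyl 15-(benzoyloxy)labd-13(E)-en-17-oate (H-5α; H-9α; CH3-10β; both C8 epimers)
Conditions: Fe(acac)3 (30 mol%), PhSiH3 (2.5 equiv), EtOH/ethylene glycol (5:1), degassed, 60 °C
Reagents that add atoms: none
Why: An iron hydride formed from Fe(acac)3 and PhSiH3 transfers a hydrogen atom to C1 of the ring alkene, the tertiary C10 radical adds to C9 (the β-carbon of the enoate), and the resulting C8 α-ester radical is reduced to an iron enolate and protonated by ethanol. The closest known reaction type is the intramolecular metal-hydride hydrogen-atom-transfer reductive olefin coupling (Giese-type), together with radical polyene cyclizations that form trans-decalins through the same C10 radical. Ring B closes in the 6-endo-trig mode, favoured by polarity and sterics over 5-exo attack at the fully substituted, ester-bearing C8. C10 is set by a chair–chair transition state in which the C5 tether stays equatorial and the methyl group becomes axial, giving the trans ring fusion (CH3-10β, H-5α), and C9 is set by the Z geometry of the enoate, which places the C11 chain trans to C7 and hence equatorial (H-9α). The step needs hydrogen-atom transfer to the ring alkene and not to the C13 alkene, which the allylic benzoate deactivates, and it needs ring closure to outrun reduction of the C10 radical, which the polarity-matched acceptor secures. The C8 configuration is inconsequential because C8 becomes trigonal in step 9.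

**Step 9**
Reactants: 14 methyl 15-(benzoyloxy)labd-13(E)-en-17-oate
Product: 17 methyl 15-(benzoyloxy)labda-7,13(E)-dien-17-oate, via selenide 15 (not isolated), via selenoxide 16 (not isolated)
Conditions: LiN(iPr)2, THF, −78 to −30 °C; PhSeBr, −78 °C; crude selenide: 3-chloroperbenzoic acid (1.05 equiv), CH2Cl2, −78 °C; iPr2NH, warm to rt
Reagents that add atoms: none
Why: Ester enolate selenenylation followed by selenoxide syn-elimination, which should run toward the accessible C7 methylene and not toward the hindered C9 methine next to quaternary C10, giving the conjugated 7,8-alkene; the benzoate has no α-hydrogen and should survive the amide base at low temperature.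

**Step 10**
Reactants: 17 methyl 15-(benzoyloxy)labda-7,13(E)-dien-17-oate
Product: 18 15-hydroxylabda-7,13(E)-dien-17-oic acid
Conditions: KOH, MeOH/H2O (4:1), 70 °C; then aq. HCl to pH 3
Reagents that add atoms: potassium hydroxide [K+].[OH-]
Why: Saponification cleaves the benzoate and the hindered conjugated methyl ester by acyl–oxygen fission, and none of the three stereocentres carries an acidic hydrogen.

**Step 11**
Reactants: 18 15-hydroxylabda-7,13(E)-dien-17-oic acid
Product: 20 15-(isobutyryloxy)labda-7,13(E)-dien-17-oic acid (target CNP0191003.1), via mixed anhydride 19 (not isolated)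
Conditions: (iPrCO)2O (2.5 equiv), pyridine, 4-(dimethylamino)pyridine (cat.), CH2Cl2, 0 °C to rt; then THF/H2O, NaHCO3, rt; acidify
Reagents that add atoms: isobutyric anhydride CC(C)C(=O)OC(=O)C(C)C
Why: Nucleophile-catalysed acylation esterifies the primary allylic alcohol while the acid is converted into the mixed anhydride 19, which mild aqueous bicarbonate hydrolyses back to the free acid without touching the isobutyrate ester.

**Compound list**

1 | 2,4,4-trimethylcyclohex-2-en-1-one | CC1=CC(C)(C)CCC1=O | starting material
2 | (1R)-2,4,4-trimethylcyclohex-2-en-1-ol | CC1=CC(C)(C)CC[C@H]1O | intermediate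
3 | (6R)-6-(1,1-diethoxyethoxy)-1,3,3-trimethylcyclohex-1-ene (mixed orthoester) | CC1=CC(C)(C)CC[C@H]1OC(C)(OCC)OCC | intermediate
4 | (6R)-6-[(1-ethoxyethenyl)oxy]-1,3,3-trimethylcyclohex-1-ene (ketene acetal) | CC1=CC(C)(C)CC[C@H]1OC(=C)OCC | intermediate
5 | ethyl 2-[(1S)-2,6,6-trimethylcyclohex-2-en-1-yl]acetate | CCOC(=O)C[C@@H]1C(C)=CCCC1(C)C | intermediate
6 | 2-[(1S)-2,6,6-trimethylcyclohex-2-en-1-yl]ethan-1-ol | OCC[C@@H]1C(C)=CCCC1(C)C | intermediate
7 | (6S)-6-(2-iodoethyl)-1,5,5-trimethylcyclohex-1-ene | ICC[C@@H]1C(C)=CCCC1(C)C | intermediate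
8 | methyl 2-[bis(2,2,2-trifluoroethoxy)phosphoryl]acetate | COC(=O)CP(=O)(OCC(F)(F)F)OCC(F)(F)F | starting material
9 | methyl (2RS)-2-[bis(2,2,2-trifluoroethoxy)phosphoryl]-4-[(1S)-2,6,6-trimethylcyclohex-2-en-1-yl]butanoate | COC(=O)C(CC[C@@H]1C(C)=CCCC1(C)C)P(=O)(OCC(F)(F)F)OCC(F)(F)F | intermediate
10 | geranyl benzoate, (2E)-3,7-dimethylocta-2,6-dien-1-yl benzoate | CC(C)=CCC/C(C)=C/COC(=O)c1ccccc1 | starting material
11 | (2E)-5-(5,5-dimethyl-1,2,4-trioxolan-3-yl)-3-methylpent-2-en-1-yl benzoate (ozonide) | CC1(C)OOC(CC/C(C)=C/COC(=O)c2ccccc2)O1 | intermediate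
12 | (2E)-3-methyl-6-oxohex-2-en-1-yl benzoate | O=CCC/C(C)=C/COC(=O)c1ccccc1 | intermediate
13 | methyl (2Z,6E)-8-(benzoyloxy)-6-methyl-2-{2-[(1S)-2,6,6-trimethylcyclohex-2-en-1-yl]ethyl}octa-2,6-dienoate | COC(=O)/C(CC[C@@H]1C(C)=CCCC1(C)C)=C\CC/C(C)=C/COC(=O)c2ccccc2 | intermediate
14 | methyl 15-(benzoyloxy)labd-13(E)-en-17-oate (H-5α, H-9α, CH3-10β; C8 left unassigned) | C/C(=C\COC(=O)c3ccccc3)CC[C@H]1C(C(=O)OC)CC[C@H]2C(C)(C)CCC[C@]12C | intermediate
15 | methyl 15-(benzoyloxy)-8-(phenylselanyl)labd-13(E)-en-17-oate (selenide) | C/C(=C\COC(=O)c3ccccc3)CC[C@H]1C([Se]c4ccccc4)(C(=O)OC)CC[C@H]2C(C)(C)CCC[C@]12C | intermediate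
16 | methyl 15-(benzoyloxy)-8-(phenylseleninyl)labd-13(E)-en-17-oate (selenoxide) | C/C(=C\COC(=O)c3ccccc3)CC[C@H]1C([Se](=O)c4ccccc4)(C(=O)OC)CC[C@H]2C(C)(C)CCC[C@]12C | intermediate
17 | methyl 15-(benzoyloxy)labda-7,13(E)-dien-17-oate | C/C(=C\COC(=O)c3ccccc3)CC[C@H]1C(C(=O)OC)=CC[C@H]2C(C)(C)CCC[C@]12C | intermediate
18 | 15-hydroxylabda-7,13(E)-dien-17-oic acid | C/C(=C\CO)CC[C@H]1C(C(=O)O)=CC[C@H]2C(C)(C)CCC[C@]12C | intermediate
19 | 15-(isobutyryloxy)labda-7,13(E)-dien-17-oic isobutyric anhydride (mixed anhydride) | C/C(=C\COC(=O)C(C)C)CC[C@H]1C(C(=O)OC(=O)C(C)C)=CC[C@H]2C(C)(C)CCC[C@]12C | intermediate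
20 | (5S,9R,10S)-15-(isobutyryloxy)labda-7,13(E)-dien-17-oic acid, CNP0191003.1 | C/C(=C\COC(=O)C(C)C)CC[C@H]1C(C(=O)O)=CC[C@H]2C(C)(C)CCC[C@]12C | target

**Step count.** Total: 11 steps. Longest linear sequence: 10 steps (steps 1–5 and 7–11; step 6 is the side branch).

**Steps most likely to fail**

1. Step 8. Hydrogen-atom transfer may go in part to the C13 alkene, or the C10 radical may be reduced before it closes the ring. Fallback: generate the same tertiary radical by halogen-atom abstraction instead of by a metal hydride. Setting out from 13, Markovnikov hydrobromination of the more electron-rich ring alkene (HBr in AcOH, CH2Cl2, −40 °C) should give methyl (2Z,6E)-8-(benzoyloxy)-2-{2-[(1S)-2-bromo-2,6,6-trimethylcyclohexyl]ethyl}-6-methylocta-2,6-dienoate F1. Slow addition of Bu3SnH with 2,2'-azobis(2-methylpropionitrile) in benzene at 80 °C should then effect the same 6-endo Giese closure in a tin hydride chain and come back to the route at 14.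

2. Step 9. Deprotonation at the hindered C8 may be incomplete, and the syn-elimination may run partly toward C9. Fallback: base-free, carboxylate-directed dehydrogenation. Setting out from 14, saponification as in step 10 should give 15-hydroxylabd-13(E)-en-17-oic acid F2. Acylation as in step 11, through the O-isobutyryl mixed anhydride F3 that is hydrolysed on work-up, should give 15-(isobutyryloxy)labd-13(E)-en-17-oic acid F4. Ligand-enabled palladium-catalysed α,β-dehydrogenation of the free acid (Pd(OAc)2, a bidentate pyridine–pyridone ligand, Ag2CO3, Na2HPO4, 100 °C) then comes back to the route at 20. In this step divalent palladium can insert only into the β-methylene C7–H bond and not into the C9 methine.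

3. Step 5. The SN2 alkylation may be slow, with competing elimination of the iodide and double alkylation of the phosphonoacetate. Fallback: Mitsunobu-type C-alkylation that bypasses the iodide. Setting out from alcohol 6 and phosphonoacetate 8, (cyanomethylene)tributylphosphorane in toluene at 100 °C should couple the two directly and come back to the route at 9; no new compound is made (F0).

**Further compounds**

F1 | step 8 | methyl (2Z,6E)-8-(benzoyloxy)-2-{2-[(1S)-2-bromo-2,6,6-trimethylcyclohexyl]ethyl}-6-methylocta-2,6-dienoate | COC(=O)/C(CC[C@@H]1C(C)(Br)CCCC1(C)C)=C\CC/C(C)=C/COC(=O)c2ccccc2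
F2 | step 9 | 15-hydroxylabd-13(E)-en-17-oic acid | C/C(=C\CO)CC[C@H]1C(C(=O)O)CC[C@H]2C(C)(C)CCC[C@]12C
F3 | step 9 | 15-(isobutyryloxy)labd-13(E)-en-17-oic isobutyric anhydride | C/C(=C\COC(=O)C(C)C)CC[C@H]1C(C(=O)OC(=O)C(C)C)CC[C@H]2C(C)(C)CCC[C@]12C
F4 | step 9 | 15-(isobutyryloxy)labd-13(E)-en-17-oic acid | C/C(=C\COC(=O)C(C)C)CC[C@H]1C(C(=O)O)CC[C@H]2C(C)(C)CCC[C@]12C
F0 | step 5 | none | none
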